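## Analysis of the target

The target is a linear tetralignol. A guaiacyl ring A, two syringyl rings B and C and a 7-methoxy-2,3-dihydrobenzofuran (ring D with its furan ring) carrying an (E)-propenal at C5 are joined in a row. Rings A/B and B/C are linked by arylglycerol β-aryl ether units Cα(H)(OH)–Cβ(H)(OAr)–CγH2OH, ring C sits on C2 of the dihydrobenzofuran, and C3 carries CH2OH.

There are six stereocentres in three isolated pairs: C2/C3 are trans (2R,3S), and each glycerol unit is (αR,βS), the erythro (anti) arrangement of α-hydroxyl and β-aryloxy group. The pairs are insulated from each other by aromatic rings, so none can control another, and a wrong-handed unit gives a diastereomer that differs only at a remote site.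

Sensitive points are the enal, the free p-hydroxybenzyl alcohol of the ring A unit (quinone methide chemistry), the electron-rich benzylic carbinols and the benzylic C2–O1 bond (ionisation under acid), and the β-aryloxy groups, which leave readily from any carbanion or metal placed on Cα. The skeleton is only a chain of C–O and C=C bond formations between simple aromatic aldehydes; the hard part is the four acyclic stereocentres.

The strategy rests on one feature. In both units the H on Cβ and the OH on Cα are the elements of water added across the Cα=Cβ bond of an aryl enol ether ArCαH=Cβ(OAr′)CγH2OR. Adding H and OH to the same face of the Z isomer (aryl cis to aryloxy) gives exactly the anti α-OH/β-OAr relationship. The relative configuration of each unit can therefore be stored in an alkene geometry and the absolute configuration in the choice of alkene face.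

## Retrosynthetic reasoning

Numbering used throughout: 1–35 as in the steps and the compound list. DBF = (2R,3S)-5-bromo-3-[(tert-butyldimethylsilyloxy)methyl]-7-methoxy-2,3-dihydro-1-benzofuran-2-yl; TBS = tert-butyldimethylsilyl; TIPS = triisopropylsilyl; Ipc = isopinocampheyl.

**35 ⇐ 34.** The four O–Si bonds are cut last. The free phenol, the p-hydroxybenzyl alcohol and the enal together are the most fragile state of the molecule, so they should appear only in the final, mild fluoride step.

**34 ⇐ 31 + 32.** The bond between C5 of ring D and the propenal chain is cut. An enal cannot pass through the hydride and borane steps, so C5 carries bromine from compound 1 onwards, and the three-carbon chain is added by a Heck reaction with acetal 32 after all reductions are done.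

**31 ⇐ 29 (key disconnection).** In both glycerol units the Cα–OH bond and the Cβ–H bond are removed, giving the bis(Z-enol ether) 29. This is where four of the six stereocentres are taken out in one operation, leaving a precursor whose only stereocentres are C2 and C3. The forward reaction must put boron on Cα and hydrogen on Cβ from the same face, choose the face at two independent alkenes, and oxidise the carbon–boron bonds before the β-aryloxy group is lost.

**29 ⇐ 28 ⇐ 27.** The allylic silyl ethers are traced back by silylation and hydride reduction to the bis(α-aryloxyacrylate) 27. The esters are what makes the Z geometry accessible, since the aryl group prefers to lie trans to the ester.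

**27 ⇐ 24 + 26; 24 ⇐ 23 + 20; 23 ⇐ 22 ⇐ 21 + 11; 21 ⇐ 19 + 20.** Each enol ether is cut twice: at the C=C bond (Horner–Wadsworth–Emmons olefination with aldehyde 26 or 11) and at the aryl O–C bond (O–H insertion of the carbenoid from diazo phosphonate 20 into phenol 23 or 19). The hindered 2,6-dimethoxyphenol oxygen is a poor partner for substitution chemistry, and carbenoid insertion forms the O–C bond under neutral conditions and delivers the olefination handle at the same time. The ring B phenol is masked as a TBS ether during the first olefination and freed for the second insertion. The ring A phenol is carried as the more base-stable TIPS ether, because it has to outlast alkaline peroxide and the Heck base.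

**19 ⇐ 17 ⇐ 15.** The C2–O1 bond of the dihydrofuran ring is cut to the diol 15. The benzylic carbinol on the trioxygenated ring C ionises readily, so the ring can be closed by acid, and C2 is then set trans to the existing C3 centre. Only C3 has to be made by an enantioselective method.

**15 ⇐ 14 ⇐ 9 + 11.** The C–C bond between the future C2 and C3 is cut as an auxiliary-controlled aldol reaction between imide 9 and aldehyde 11. This places the C3 stereocentre under the control of oxazolidinone 7 and uses the same aldehyde 11 that serves later in the olefination.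

**9 ⇐ 6 + 7; 6 ⇐ 3 ⇐ 2 ⇐ 1.** The arylacetic acid 6 comes from the commercial salicylaldehyde 1 by phenol protection and a one-carbon homologation through the trichloromethyl carbinol 3.

**11 ⇐ 10; 26 ⇐ 25.** The two aldehyde partners are the silyl ethers of syringaldehyde 10 and vanillin 25.

## Alternatives that were turned down

All three alternatives are ways to build the ring CD dihydrobenzofuran. None of them addresses the four stereocentres of the glycerol units, which would still need a method of their own.

**Alternative 1: rhodium carbenoid C–H insertion forming C2–C3.**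
- Disconnection and key step: the C2–C3 bond is cut. The aryldiazoacetate A1, in which the ring D phenol oxygen carries the ring C benzyl group, is decomposed by a chiral dirhodium tetracarboxylate of the Rh2(O2CR*)4 type. The carbenoid inserts into the benzylic ether C–H bond, and base epimerises the kinetic cis ester to the trans ester A2.
- For: chirality is catalytic, the ring and both stereocentres are made in one step from an achiral precursor, and the ester is a direct precursor of the C3 hydroxymethyl group.
- Against: the insertion gives the cis ester first. The epimerisation then runs through an ester enolate that has the C2–O1 bond in the β-position, so ring opening by elimination competes and can erode C2. The trioxygenated benzyl ring and the ether oxygen are both reactive towards an electrophilic carbenoid (arene addition, ylide formation). A1 itself needs a homologation, a benzylation with a separately made benzyl halide and a diazo transfer.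
- Comparison: it is stronger than the chosen route in not needing a stoichiometric auxiliary. In exchange, the chosen route builds ring CD by an auxiliary aldol sequence of dependable stereochemical outcome and spends its one unprecedented step on four stereocentres instead of two.

**Alternative 2: anodic quinone methide closure.**
- Disconnection and key step: the C2–O1 bond is cut. Anodic oxidation of the ring C phenol of the diarylpropanol A3 gives a para-quinone methide, and the ring D phenol oxygen adds to the methide carbon to give A4.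
- For: no protecting groups, and C2 is set by the existing C3 centre through the trans preference of the ring closure. A4 carries the free phenol and alcohol that the chosen route reaches only after steps 8 and 9.
- Against: A3 has two oxidisable phenols that differ only modestly in potential. The quinone methide can be intercepted by the solvent. The product is again a syringyl phenol that can be oxidised further. A3 still needs its own enantioselective synthesis.
- Comparison: the chosen route reaches the same cationic ring closure (step 8) without an oxidant, because the aldol reaction installs the benzylic oxygen at the correct oxidation level. Alternative 2 is the more atom-economical way to the same ring, but it adds an electrochemical chemoselectivity problem.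

**Alternative 3: sulfonium ylide [4+1] annulation.**
- Disconnection and key step: C2–C3 and C2–O1 are cut together. The ylide from the benzylic sulfonium salt A6 (or its enantiomer) adds to the ortho-quinone methide A5 generated in situ, and the phenoxide displaces the sulfide to give A7.
- For: it is the most convergent route to ring CD. Two bonds, the ring and both stereocentres form in one step, the trans relationship follows from the addition–displacement mechanism, and A7 already carries a useful protecting-group pattern. It would reach the equivalent of 19 in clearly fewer steps than the chosen route, and it places its risk early.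
- Against: A5 has a CH2 group next to the methide carbon and can tautomerise to a vinylphenol or lose the silyloxy group. The ylide is only semi-stabilised and electron-rich, a class for which enantiocontrol in this annulation is not established. Any shortfall in enantiopurity of ring CD turns into diastereomers of the tetramer.
- Comparison: the chosen strategy accepts a longer ring CD synthesis but gets it enantiopure by auxiliary control. Its single untested step then sets four stereocentres under reagent control, with the relative configuration fixed by alkene geometry.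

Key step: step 18

Remark on the chemistry: the facial sense of the borane addition is assigned by analogy with IpcBH2 additions to trisubstituted aryl alkenes. On that analogy the reagent derived from (−)-α-pinene is expected to give the (αR,βS) units. Both antipodes of the reagent are available, so the assignment would be checked on a one-unit model and the hand changed if needed.

## Route

**Step 1**
Reactants: 1 5-bromo-2-hydroxy-3-methoxybenzaldehyde
Product: 2 5-bromo-3-methoxy-2-(methoxymethoxy)benzaldehyde
Conditions: MOMCl, i-Pr2NEt, CH2Cl2, 0 °C → rt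
Reagents that add atoms: chloromethyl methyl ether, COCCl
Why: O-alkylation of the phenol; the acetal resists the bases, hydrides and boron reagents of steps 2–7 and is removed by the acid of step 8.

**Step 2**
Reactants: 2 5-bromo-3-methoxy-2-(methoxymethoxy)benzaldehyde
Product: 3 (±)-1-[5-bromo-3-methoxy-2-(methoxymethoxy)phenyl]-2,2,2-trichloroethanol
Conditions: CHCl3, DBU, 0 °C → rt
Reagents that add atoms: chloroform, ClC(Cl)Cl
Why: amidine-promoted addition of the trichloromethyl anion to the aldehyde, the first half of a Jocic-type homologation; the new carbinol centre is racemic and is destroyed in step 3.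

**Step 3**
Reactants: 3 (±)-1-[5-bromo-3-methoxy-2-(methoxymethoxy)phenyl]-2,2,2-trichloroethanol
Product: 6 [5-bromo-3-methoxy-2-(methoxymethoxy)phenyl]acetic acid, via gem-dichlorooxirane 4 (not isolated), via arylacetyl chloride 5 (not isolated)
Conditions: NaBH4, NaOH, t-BuOH–H2O, 55 °C; then aq. KHSO4, 0 °C
Reagents that add atoms: sodium hydroxide, [Na+].[OH-]
Why: reductive Jocic reaction: the alkoxide closes to oxirane 4, hydride opens it at the benzylic carbon to acid chloride 5, and hydroxide hydrolyses 5; the aryl bromide and the acetal are inert to borohydride and base.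

**Step 4**
Reactants: 6 [5-bromo-3-methoxy-2-(methoxymethoxy)phenyl]acetic acid; 7 (R)-4-benzyl-1,3-oxazolidin-2-one
Product: 9 (R)-4-benzyl-3-{[5-bromo-3-methoxy-2-(methoxymethoxy)phenyl]acetyl}-1,3-oxazolidin-2-one, via mixed pivalic anhydride 8 (not isolated)
Conditions: t-BuCOCl, Et3N, THF, −20 °C; then 7, LiCl, −20 °C → rt
Reagents that add atoms: none
Why: N-acylation of the oxazolidinone through the mixed anhydride, which is attacked at the less hindered arylacetyl carbonyl; no strong base is needed, so the acidic benzylic CH2 is not disturbed.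

**Step 5**
Reactants: 10 syringaldehyde
Product: 11 4-(tert-butyldimethylsilyloxy)-3,5-dimethoxybenzaldehyde
Conditions: TBSCl, imidazole, DMF, rt
Reagents that add atoms: tert-butyldimethylsilyl chloride, CC(C)(C)[Si](C)(C)Cl
Why: silylation of the phenol; the same aldehyde serves as aldol partner in step 6 and as olefination partner in step 11.

**Step 6**
Reactants: 9 (R)-4-benzyl-3-{[5-bromo-3-methoxy-2-(methoxymethoxy)phenyl]acetyl}-1,3-oxazolidin-2-one; 11 4-(tert-butyldimethylsilyloxy)-3,5-dimethoxybenzaldehyde
Product: 14 (R)-4-benzyl-3-[(2R,3R)-2-[5-bromo-3-methoxy-2-(methoxymethoxy)phenyl]-3-[4-(tert-butyldimethylsilyloxy)-3,5-dimethoxyphenyl]-3-hydroxypropanoyl]-1,3-oxazolidin-2-one, via boron enolate 12 (not isolated), via boron aldolate 13 (not isolated)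
Conditions: n-Bu2BOTf, i-Pr2NEt, CH2Cl2, 0 °C; 11, −78 → 0 °C; pH 7 buffer, MeOH, 30% H2O2, 0 °C
Reagents that add atoms: none
Why: Evans syn aldol reaction: the Z boron enolate 12 reacts through a closed chair transition state on the face away from the benzyl group of the auxiliary, which sets the aryl-bearing carbon as R (it becomes C3 of the dihydrobenzofuran); the carbinol centre formed at the same time is re-set in step 8.

**Step 7**
Reactants: 14 the aldol adduct of step 6
Product: 15 (1R,2S)-2-[5-bromo-3-methoxy-2-(methoxymethoxy)phenyl]-1-[4-(tert-butyldimethylsilyloxy)-3,5-dimethoxyphenyl]propane-1,3-diol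
Conditions: LiBH4, MeOH (1 equiv), THF, 0 °C
Reagents that add atoms: none
Why: reductive cleavage of the imide to the primary alcohol with recovery of 7; hydride conditions are not basic enough to epimerise the aryl-bearing centre, and the aryl bromide and silyl ether are untouched.

**Step 8**
Reactants: 15 (1R,2S)-2-[5-bromo-3-methoxy-2-(methoxymethoxy)phenyl]-1-[4-(tert-butyldimethylsilyloxy)-3,5-dimethoxyphenyl]propane-1,3-diol
Product: 17 [(2R,3S)-5-bromo-2-[4-(tert-butyldimethylsilyloxy)-3,5-dimethoxyphenyl]-7-methoxy-2,3-dihydro-1-benzofuran-3-yl]methanol, via phenolic diol 16 (not isolated)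
Conditions: HCl (1.25 M in MeOH), 0 °C → rt
Reagents that add atoms: none
Why: acid removes the methoxymethyl group to give 16 and ionises the electron-rich benzylic carbinol, and the ortho phenol closes the five-membered ring onto the cationic carbon; the closure is reversible under acid and settles with the aryl group trans to CH2OH, so C2 (R) is set by C3 (S). Any material that loses the aryl silyl group here is carried on, because step 9 converges both forms.

**Step 9**
Reactants: 17 the dihydrobenzofuran alcohol of step 8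
Product: 19 4-DBF-2,6-dimethoxyphenol, via bis-silyl ether 18 (not isolated)
Conditions: TBSCl, imidazole, DMF, rt; then MeOH, K2CO3, rt
Reagents that add atoms: tert-butyldimethylsilyl chloride, CC(C)(C)[Si](C)(C)Cl
Why: silylation of the primary alcohol, then methanolysis of the aryl silyl ether, which is far more base-labile than the alkyl silyl ether; this leaves only the ring C phenol free.

**Step 10**
Reactants: 19 4-DBF-2,6-dimethoxyphenol; 20 ethyl diazo(diethoxyphosphoryl)acetate
Product: 21 ethyl (diethoxyphosphoryl)(4-DBF-2,6-dimethoxyphenoxy)acetate (both epimers at the phosphonate carbon)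
Conditions: Rh2(OAc)4 (2 mol %), toluene, 90 °C, slow addition of 20
Reagents that add atoms: none
Why: rhodium carbenoid O–H insertion: the electrophilic carbenoid is captured by the phenol oxygen and a proton shift completes the insertion; the stereocentre at the phosphonate carbon is lost in step 11.

**Step 11**
Reactants: 21 the phosphonate of step 10; 11 4-(tert-butyldimethylsilyloxy)-3,5-dimethoxybenzaldehyde
Product: 22 ethyl (Z)-2-(4-DBF-2,6-dimethoxyphenoxy)-3-[4-(tert-butyldimethylsilyloxy)-3,5-dimethoxyphenyl]prop-2-enoate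
Conditions: NaH, THF, 0 °C → rt
Reagents that add atoms: none
Why: Horner–Wadsworth–Emmons olefination; reversible addition and elimination through the less crowded adduct should place the aryl group trans to the ester, which is the Z isomer (aryl cis to aryloxy). Any E isomer must be removed here, because it would become a threo unit in step 18.

**Step 12**
Reactants: 22 the acrylate of step 11
Product: 23 ethyl (Z)-2-(4-DBF-2,6-dimethoxyphenoxy)-3-(4-hydroxy-3,5-dimethoxyphenyl)prop-2-enoate
Conditions: KHF2, MeOH–THF, rt
Reagents that add atoms: none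
Why: bifluoride cleaves the aryl silyl ether selectively; the alkyl silyl ether and the ethyl ester are stable under these near-neutral conditions.

**Step 13**
Reactants: 23 the phenol of step 12; 20 ethyl diazo(diethoxyphosphoryl)acetate
Product: 24 ethyl (Z)-2-(4-DBF-2,6-dimethoxyphenoxy)-3-{4-[1-(diethoxyphosphoryl)-2-ethoxy-2-oxoethoxy]-3,5-dimethoxyphenyl}prop-2-enoate (both epimers at the phosphonate carbon)
Conditions: Rh2(OAc)4 (2 mol %), toluene, 90 °C, slow addition of 20
Reagents that add atoms: none
Why: second rhodium carbenoid O–H insertion; insertion into the phenol should be much faster than cyclopropanation of the hindered, trisubstituted acrylate double bond by this acceptor-substituted carbenoid.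

**Step 14**
Reactants: 25 vanillin
Product: 26 3-methoxy-4-(triisopropylsilyloxy)benzaldehyde
Conditions: TIPSCl, imidazole, DMF, rt
Reagents that add atoms: triisopropylsilyl chloride, CC(C)[Si](Cl)(C(C)C)C(C)C
Why: silylation of the phenol; the bulkier silyl group is chosen because this aryl ether must survive alkaline peroxide in step 18 and carbonate in step 19.

**Step 15**
Reactants: 24 the phosphonate of step 13; 26 3-methoxy-4-(triisopropylsilyloxy)benzaldehyde
Product: 27 ethyl (Z)-2-{4-[(Z)-2-(4-DBF-2,6-dimethoxyphenoxy)-3-ethoxy-3-oxoprop-1-enyl]-2,6-dimethoxyphenoxy}-3-[3-methoxy-4-(triisopropylsilyloxy)phenyl]prop-2-enoate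
Conditions: NaH, THF, 0 °C → rt
Reagents that add atoms: none
Why: second Horner–Wadsworth–Emmons olefination with the same preference for aryl trans to ester; the existing acrylate has no acidic hydrogen and is not affected.

**Step 16**
Reactants: 27 the bis(acrylate) of step 15
Product: 28 (Z)-2-{4-[(Z)-2-(4-DBF-2,6-dimethoxyphenoxy)-3-hydroxyprop-1-enyl]-2,6-dimethoxyphenoxy}-3-[3-methoxy-4-(triisopropylsilyloxy)phenyl]prop-2-en-1-ol
Conditions: i-Bu2AlH (6 equiv), CH2Cl2, −78 → −40 °C; aq. KNa tartrate
Reagents that add atoms: none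
Why: 1,2-reduction of both conjugated esters to the allylic alcohols; the double-bond geometry, the aryl bromide and the silyl ethers are unchanged at this temperature, and the neutral work-up protects the acid-sensitive enol ethers.

**Step 17**
Reactants: 28 the bis(allylic alcohol) of step 16
Product: 29 bis(tert-butyldimethylsilyl) ether of 28, the bis(Z-enol ether)
Conditions: TBSCl, imidazole, DMF, 0 °C → rt; Et3N-treated silica
Reagents that add atoms: tert-butyldimethylsilyl chloride, CC(C)(C)[Si](C)(C)Cl
Why: silylation of both primary allylic alcohols so that no O–H bond consumes or redirects the borane in step 18.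

**Step 18**
Reactants: 29 the bis(Z-enol ether)
Product: 31 the bis-erythro diol with (1R,2S) configuration in both units, via bis(alkylborane) 30 (not isolated)
Conditions: IpcBH2 from (−)-α-pinene (4 equiv; freed from (IpcBH2)2·TMEDA with BF3·OEt2, precipitate filtered off), THF, −25 → 0 °C; then 3 M NaOH, 30% H2O2, −10 → 0 °C
Reagents that add atoms: hydrogen peroxide, OO
Why: Proposed new method: asymmetric hydroboration of a Z aryl enol ether ArCαH=Cβ(OAr′)CH2OSi with a chiral monoalkylborane has not been described; the closest known reactions are the IpcBH2 hydroboration–oxidation of trisubstituted aryl alkenes and the hydroboration–oxidation of simple enol ethers, both four-centre syn additions followed by oxidation with retention. Boron should go to Cα in both units because three effects agree: Cα is the less substituted carbon, it is benzylic, and the enol ether oxygen polarises the alkene so that hydride goes to the oxygen-bearing Cβ. H and B add to one face in a concerted step and the carbon–boron to carbon–oxygen migration keeps configuration, so the Z geometry of 29 becomes the anti (erythro) Cα–OH/Cβ–OAr relationship in each unit. The face is chosen by the reagent: by analogy with 1-arylcycloalkenes, the borane from (−)-α-pinene should place boron on the face of Cα that gives the R carbinol and with it the S aryloxy carbon, and the same preference is expected at both enol ethers because they are insulated from each other and from C2/C3 by aromatic rings. No ring is closed; two Cα–O bonds and two Cβ–H bonds are formed and four stereocentres are set. The step needs regioselectivity (secured by the substitution pattern), geometric purity (secured in steps 11 and 15) and facial selectivity (secured by the reagent), and the aryl bromide, aryl ethers and silyl ethers do not react with alkylboranes. The β-aryloxyalkylborane 30 can lose an aryloxyboron fragment by β-elimination, so BF3 is removed as its TMEDA adduct beforehand, the temperature stays at or below 0 °C and 30 is oxidised cold without isolation.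

**Step 19**
Reactants: 31 the bis-erythro diol of step 18; 32 acrolein diethyl acetal
Product: 34 the tetrasilylated (E)-enal, via diethyl acetal 33 (not isolated)
Conditions: Pd(OAc)2 (5 mol %), n-Bu4NOAc, K2CO3, KCl, DMF, 90 °C; then PPTS, acetone–H2O, rt
Reagents that add atoms: water, O
Why: Heck reaction: oxidative addition of the aryl bromide to zerovalent palladium, insertion of the terminal alkene and β-hydride elimination towards the benzylic side give the (E)-cinnamyl acetal 33, which mild acid hydrolyses to the enal. Partial loss of the aryl silyl ether under the carbonate would be of no consequence, since step 20 removes all silyl groups.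

**Step 20**
Reactants: 34 the tetrasilylated (E)-enal
Product: 35 CNP0192639.1
Conditions: n-Bu4NF, AcOH (1:1), THF, 0 °C → rt
Reagents that add atoms: none
Why: fluoride cleaves the three alkyl TBS ethers and the aryl TIPS ether; acetic acid buffers the phenoxide and alkoxides so that the enal and the p-hydroxybenzyl alcohol are not exposed to free base, and no stereocentre is touched.

## Compound list

1 | 5-bromo-2-hydroxy-3-methoxybenzaldehyde | COc1cc(Br)cc(C=O)c1O | starting material
2 | 5-bromo-3-methoxy-2-(methoxymethoxy)benzaldehyde | COCOc1c(OC)cc(Br)cc1C=O | intermediate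
3 | (±)-1-[5-bromo-3-methoxy-2-(methoxymethoxy)phenyl]-2,2,2-trichloroethanol | COCOc1c(OC)cc(Br)cc1C(O)C(Cl)(Cl)Cl | intermediate
4 | (±)-3-[5-bromo-3-methoxy-2-(methoxymethoxy)phenyl]-2,2-dichlorooxirane | COCOc1c(OC)cc(Br)cc1C1OC1(Cl)Cl | intermediate
5 | [5-bromo-3-methoxy-2-(methoxymethoxy)phenyl]acetyl chloride | COCOc1c(OC)cc(Br)cc1CC(=O)Cl | intermediate
6 | [5-bromo-3-methoxy-2-(methoxymethoxy)phenyl]acetic acid | COCOc1c(OC)cc(Br)cc1CC(=O)O | intermediate
7 | (R)-4-benzyl-1,3-oxazolidin-2-one | O=C1OC[C@@H](Cc2ccccc2)N1 | starting material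
8 | [5-bromo-3-methoxy-2-(methoxymethoxy)phenyl]acetic pivalic anhydride | COCOc1c(OC)cc(Br)cc1CC(=O)OC(=O)C(C)(C)C | intermediate
9 | (R)-4-benzyl-3-{[5-bromo-3-methoxy-2-(methoxymethoxy)phenyl]acetyl}-1,3-oxazolidin-2-one | O=C1OC[C@@H](Cc2ccccc2)N1C(=O)Cc1cc(Br)cc(OC)c1OCOC | intermediate
10 | syringaldehyde | COc1cc(C=O)cc(OC)c1O | starting material
11 | 4-(tert-butyldimethylsilyloxy)-3,5-dimethoxybenzaldehyde | COc1cc(C=O)cc(OC)c1O[Si](C)(C)C(C)(C)C | intermediate
12 | dibutylboron (Z)-enolate of 9 | CCCCB(CCCC)O/C(=C\c1cc(Br)cc(OC)c1OCOC)N1[C@H](Cc2ccccc2)COC1=O | intermediate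
13 | O-dibutylboryl aldolate of 14 | O=C1OC[C@@H](Cc2ccccc2)N1C(=O)[C@H](c1cc(Br)cc(OC)c1OCOC)[C@@H](OB(CCCC)CCCC)c1cc(OC)c(O[Si](C)(C)C(C)(C)C)c(OC)c1 | intermediate
14 | (R)-4-benzyl-3-[(2R,3R)-2-[5-bromo-3-methoxy-2-(methoxymethoxy)phenyl]-3-[4-(tert-butyldimethylsilyloxy)-3,5-dimethoxyphenyl]-3-hydroxypropanoyl]-1,3-oxazolidin-2-one | O=C1OC[C@@H](Cc2ccccc2)N1C(=O)[C@H](c1cc(Br)cc(OC)c1OCOC)[C@@H](O)c1cc(OC)c(O[Si](C)(C)C(C)(C)C)c(OC)c1 | intermediate
15 | (1R,2S)-2-[5-bromo-3-methoxy-2-(methoxymethoxy)phenyl]-1-[4-(tert-butyldimethylsilyloxy)-3,5-dimethoxyphenyl]propane-1,3-diol | OC[C@H](c1cc(Br)cc(OC)c1OCOC)[C@@H](O)c1cc(OC)c(O[Si](C)(C)C(C)(C)C)c(OC)c1 | intermediate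
16 | (1R,2S)-2-(5-bromo-2-hydroxy-3-methoxyphenyl)-1-[4-(tert-butyldimethylsilyloxy)-3,5-dimethoxyphenyl]propane-1,3-diol | OC[C@H](c1cc(Br)cc(OC)c1O)[C@@H](O)c1cc(OC)c(O[Si](C)(C)C(C)(C)C)c(OC)c1 | intermediate
17 | [(2R,3S)-5-bromo-2-[4-(tert-butyldimethylsilyloxy)-3,5-dimethoxyphenyl]-7-methoxy-2,3-dihydro-1-benzofuran-3-yl]methanol | CC(C)(C)[Si](C)(C)Oc1c(OC)cc([C@@H]2Oc3c(OC)cc(Br)cc3[C@H]2CO)cc1OC | intermediate
18 | tert-butyldimethylsilyl ether of 17 (bis-silyl ether) | CC(C)(C)[Si](C)(C)Oc1c(OC)cc([C@@H]2Oc3c(OC)cc(Br)cc3[C@H]2CO[Si](C)(C)C(C)(C)C)cc1OC | intermediate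
19 | 4-[(2R,3S)-5-bromo-3-[(tert-butyldimethylsilyloxy)methyl]-7-methoxy-2,3-dihydro-1-benzofuran-2-yl]-2,6-dimethoxyphenol | Oc1c(OC)cc([C@@H]2Oc3c(OC)cc(Br)cc3[C@H]2CO[Si](C)(C)C(C)(C)C)cc1OC | intermediate
20 | ethyl diazo(diethoxyphosphoryl)acetate | CCOC(=O)C(=[N+]=[N-])P(=O)(OCC)OCC | starting material
21 | ethyl (diethoxyphosphoryl)(4-DBF-2,6-dimethoxyphenoxy)acetate | CCOC(=O)C(Oc1c(OC)cc([C@@H]2Oc3c(OC)cc(Br)cc3[C@H]2CO[Si](C)(C)C(C)(C)C)cc1OC)P(=O)(OCC)OCC | intermediate
22 | ethyl (Z)-2-(4-DBF-2,6-dimethoxyphenoxy)-3-[4-(tert-butyldimethylsilyloxy)-3,5-dimethoxyphenyl]prop-2-enoate | CCOC(=O)/C(Oc1c(OC)cc([C@@H]2Oc3c(OC)cc(Br)cc3[C@H]2CO[Si](C)(C)C(C)(C)C)cc1OC)=C/c1cc(OC)c(O[Si](C)(C)C(C)(C)C)c(OC)c1 | intermediate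
23 | ethyl (Z)-2-(4-DBF-2,6-dimethoxyphenoxy)-3-(4-hydroxy-3,5-dimethoxyphenyl)prop-2-enoate | CCOC(=O)/C(Oc1c(OC)cc([C@@H]2Oc3c(OC)cc(Br)cc3[C@H]2CO[Si](C)(C)C(C)(C)C)cc1OC)=C/c1cc(OC)c(O)c(OC)c1 | intermediate
24 | ethyl (Z)-2-(4-DBF-2,6-dimethoxyphenoxy)-3-{4-[1-(diethoxyphosphoryl)-2-ethoxy-2-oxoethoxy]-3,5-dimethoxyphenyl}prop-2-enoate | CCOC(=O)C(Oc1c(OC)cc(/C=C(/C(=O)OCC)Oc2c(OC)cc([C@@H]3Oc4c(OC)cc(Br)cc4[C@H]3CO[Si](C)(C)C(C)(C)C)cc2OC)cc1OC)P(=O)(OCC)OCC | intermediate
25 | vanillin | COc1cc(C=O)ccc1O | starting material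
26 | 3-methoxy-4-(triisopropylsilyloxy)benzaldehyde | COc1cc(C=O)ccc1O[Si](C(C)C)(C(C)C)C(C)C | intermediate
27 | ethyl (Z)-2-{4-[(Z)-2-(4-DBF-2,6-dimethoxyphenoxy)-3-ethoxy-3-oxoprop-1-enyl]-2,6-dimethoxyphenoxy}-3-[3-methoxy-4-(triisopropylsilyloxy)phenyl]prop-2-enoate | COc1cc(/C=C(/C(=O)OCC)Oc2c(OC)cc(/C=C(/C(=O)OCC)Oc3c(OC)cc([C@@H]4Oc5c(OC)cc(Br)cc5[C@H]4CO[Si](C)(C)C(C)(C)C)cc3OC)cc2OC)ccc1O[Si](C(C)C)(C(C)C)C(C)C | intermediate
28 | (Z)-2-{4-[(Z)-2-(4-DBF-2,6-dimethoxyphenoxy)-3-hydroxyprop-1-enyl]-2,6-dimethoxyphenoxy}-3-[3-methoxy-4-(triisopropylsilyloxy)phenyl]prop-2-en-1-ol | COc1cc(/C=C(/CO)Oc2c(OC)cc(/C=C(/CO)Oc3c(OC)cc([C@@H]4Oc5c(OC)cc(Br)cc5[C@H]4CO[Si](C)(C)C(C)(C)C)cc3OC)cc2OC)ccc1O[Si](C(C)C)(C(C)C)C(C)C | intermediate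
29 | bis(tert-butyldimethylsilyl) ether of 28, the bis(Z-enol ether) | COc1cc(/C=C(/CO[Si](C)(C)C(C)(C)C)Oc2c(OC)cc(/C=C(/CO[Si](C)(C)C(C)(C)C)Oc3c(OC)cc([C@@H]4Oc5c(OC)cc(Br)cc5[C@H]4CO[Si](C)(C)C(C)(C)C)cc3OC)cc2OC)ccc1O[Si](C(C)C)(C(C)C)C(C)C | intermediate
30 | bis[hydrido(isopinocampheyl)boryl] adduct of 29, boron on both Cα | COc1cc([C@@H](B[C@H]2C[C@H]3C[C@@H]([C@@H]2C)C3(C)C)[C@H](CO[Si](C)(C)C(C)(C)C)Oc2c(OC)cc([C@@H](B[C@H]3C[C@H]4C[C@@H]([C@@H]3C)C4(C)C)[C@H](CO[Si](C)(C)C(C)(C)C)Oc3c(OC)cc([C@@H]4Oc5c(OC)cc(Br)cc5[C@H]4CO[Si](C)(C)C(C)(C)C)cc3OC)cc2OC)ccc1O[Si](C(C)C)(C(C)C)C(C)C | intermediate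
31 | (1R,2S)-2-{4-[(1R,2S)-2-(4-DBF-2,6-dimethoxyphenoxy)-3-(tert-butyldimethylsilyloxy)-1-hydroxypropyl]-2,6-dimethoxyphenoxy}-3-(tert-butyldimethylsilyloxy)-1-[3-methoxy-4-(triisopropylsilyloxy)phenyl]propan-1-ol | COc1cc([C@@H](O)[C@H](CO[Si](C)(C)C(C)(C)C)Oc2c(OC)cc([C@@H](O)[C@H](CO[Si](C)(C)C(C)(C)C)Oc3c(OC)cc([C@@H]4Oc5c(OC)cc(Br)cc5[C@H]4CO[Si](C)(C)C(C)(C)C)cc3OC)cc2OC)ccc1O[Si](C(C)C)(C(C)C)C(C)C | intermediate
32 | acrolein diethyl acetal (3,3-diethoxyprop-1-ene) | C=CC(OCC)OCC | starting material
33 | diethyl acetal of 34: 31 with (E)-3,3-diethoxyprop-1-enyl in place of bromine | COc1cc([C@@H](O)[C@H](CO[Si](C)(C)C(C)(C)C)Oc2c(OC)cc([C@@H](O)[C@H](CO[Si](C)(C)C(C)(C)C)Oc3c(OC)cc([C@@H]4Oc5c(OC)cc(/C=C/C(OCC)OCC)cc5[C@H]4CO[Si](C)(C)C(C)(C)C)cc3OC)cc2OC)ccc1O[Si](C(C)C)(C(C)C)C(C)C | intermediate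
34 | tetrasilylated enal: 31 with (E)-3-oxoprop-1-enyl in place of bromine | COc1cc([C@@H](O)[C@H](CO[Si](C)(C)C(C)(C)C)Oc2c(OC)cc([C@@H](O)[C@H](CO[Si](C)(C)C(C)(C)C)Oc3c(OC)cc([C@@H]4Oc5c(OC)cc(/C=C/C=O)cc5[C@H]4CO[Si](C)(C)C(C)(C)C)cc3OC)cc2OC)ccc1O[Si](C(C)C)(C(C)C)C(C)C | intermediate
35 | CNP0192639.1: (E)-3-[(2R,3S)-dihydrobenzofuran-5-yl]propenal carrying 3-CH2OH, 7-OMe and the 2-aryl chain with two (αR,βS) guaiacyl/syringyl glycerol β-aryl ether units | COc1cc([C@@H](O)[C@H](CO)Oc2c(OC)cc([C@@H](O)[C@H](CO)Oc3c(OC)cc([C@@H]4Oc5c(OC)cc(/C=C/C=O)cc5[C@H]4CO)cc3OC)cc2OC)ccc1O | target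

## Step count and least certain steps

Total step count: 20. Longest linear sequence: 18 (steps 1–4, 6–13, 15–20, from compound 1).

**Step 18 (key step, carries the "Proposed new method" label).**
- What may go wrong: β-elimination of an aryloxyboron fragment from the β-aryloxyalkylborane before oxidation, which would sever the ether links. The aryloxide is a good leaving group next to boron and any residual Lewis acid catalyses the process.
- Also possible: incomplete face discrimination at one of the two independent enol ethers, which would show up as diastereomers, and slow addition to the hindered trisubstituted alkenes, which lengthens the lifetime of the borane.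
- Fallback with known chemistry (sets out from 19, returns at 31): the two units are built one after the other by auxiliary-controlled glycolate aldol reactions, which give the threo series, and both carbinols are inverted at the end.
  - Phenol 19 is alkylated with commercial (R)-4-benzyl-3-(chloroacetyl)oxazolidin-2-one (K2CO3, DMF) to the aryloxyacetyl imide F1.
  - n-Bu2BOTf/i-Pr2NEt and aldehyde 11 give the syn aldol adduct F2, and LiBH4 gives the threo diol F3.
  - TBSCl/imidazole at 0 °C silylates the primary hydroxyl to the silyl ether F4, and K2CO3/MeOH in the same flask frees the ring B phenol F5.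
  - The sequence is repeated: alkylation to the imide F6, boron aldol reaction with aldehyde 26 (one further equivalent of n-Bu2BOTf carries the free carbinol as its borinate) to the syn aldol adduct F7, LiBH4 to the triol F8, and primary silylation to the bis-threo diol F9, the Cα,Cα′ bis-epimer of 31.
  - A double Mitsunobu reaction (4-nitrobenzoic acid, PPh3, diisopropyl azodicarboxylate) inverts both benzylic carbinols to the bis(4-nitrobenzoate) F10, and K2CO3/MeOH releases 31.

**Step 10 (and its repeat, step 13).**
- What may go wrong: slow carbenoid capture by the hindered, hydrogen-bonded 2,6-dimethoxyphenol, so that carbenoid dimerisation or attack on other sites (the benzylic C2–H, and in step 13 the acrylate double bond) takes over.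
- Fallback (sets out from 19, returns at 21): O-alkylation of 19 with ethyl bromoacetate (K2CO3, acetone) gives the aryloxyacetate F11. Its lithium enolate (LiN(i-Pr)2, THF, −78 °C) is phosphinylated on carbon with ClP(OEt)2 to the phosphonite F12, which H2O2 oxidises in the same flask to 21.

**Step 11 (and its repeat, step 15).**
- What may go wrong: incomplete Z selectivity of the olefination, because the α-aryloxy group reduces the steric bias between the two elimination pathways. Every E alkene carried forward becomes a threo unit.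
- Fallback (sets out from 19, returns at 22): the aryloxyacetate F11 is made as above. Its lithium enolate adds to aldehyde 11 to give the β-hydroxy ester F13 as a mixture of diastereomers. Mesylation (MsCl, Et3N) gives the mesylate F14, and DBU eliminates through the ester enolate to 22. This stepwise elimination is under product-stability control and favours aryl trans to ester whatever the configuration of F13.

**Step 19.**
- What may go wrong: sluggish oxidative addition of the electron-rich aryl bromide under ligand-free conditions. The consequences would be reductive loss of bromine at the expense of a benzylic carbinol, β-hydride elimination towards the acetal carbon (which gives a saturated ester after hydrolysis), or base-induced loss of the aryl silyl ether followed by degradation of the phenoxide at 90 °C.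
- Fallback (sets out from 31, returns at 34 through the same acetal 33): Suzuki–Miyaura coupling of 31 with commercial (E)-2-(3,3-diethoxyprop-1-enyl)-4,4,5,5-tetramethyl-1,3,2-dioxaborolane (Pd(dppf)Cl2, K3PO4, dioxane–H2O, 70 °C), then the same mild acid hydrolysis. The alkene geometry comes from the boronate, and no new compound is needed.

## Further compounds

F1 | step 18 | (R)-4-benzyl-3-[(4-DBF-2,6-dimethoxyphenoxy)acetyl]-1,3-oxazolidin-2-one | O=C1OC[C@@H](Cc2ccccc2)N1C(=O)COc1c(OC)cc([C@@H]2Oc3c(OC)cc(Br)cc3[C@H]2CO[Si](C)(C)C(C)(C)C)cc1OC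
F2 | step 18 | (R)-4-benzyl-3-[(2R,3S)-2-(4-DBF-2,6-dimethoxyphenoxy)-3-[4-(tert-butyldimethylsilyloxy)-3,5-dimethoxyphenyl]-3-hydroxypropanoyl]-1,3-oxazolidin-2-one | O=C1OC[C@@H](Cc2ccccc2)N1C(=O)[C@H](Oc1c(OC)cc([C@@H]2Oc3c(OC)cc(Br)cc3[C@H]2CO[Si](C)(C)C(C)(C)C)cc1OC)[C@@H](O)c1cc(OC)c(O[Si](C)(C)C(C)(C)C)c(OC)c1
F3 | step 18 | (1S,2S)-2-(4-DBF-2,6-dimethoxyphenoxy)-1-[4-(tert-butyldimethylsilyloxy)-3,5-dimethoxyphenyl]propane-1,3-diol | COc1cc([C@H](O)[C@H](CO)Oc2c(OC)cc([C@@H]3Oc4c(OC)cc(Br)cc4[C@H]3CO[Si](C)(C)C(C)(C)C)cc2OC)cc(OC)c1O[Si](C)(C)C(C)(C)C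
F4 | step 18 | (1S,2S)-2-(4-DBF-2,6-dimethoxyphenoxy)-3-(tert-butyldimethylsilyloxy)-1-[4-(tert-butyldimethylsilyloxy)-3,5-dimethoxyphenyl]propan-1-ol | COc1cc([C@H](O)[C@H](CO[Si](C)(C)C(C)(C)C)Oc2c(OC)cc([C@@H]3Oc4c(OC)cc(Br)cc4[C@H]3CO[Si](C)(C)C(C)(C)C)cc2OC)cc(OC)c1O[Si](C)(C)C(C)(C)C
F5 | step 18 | 4-[(1S,2S)-2-(4-DBF-2,6-dimethoxyphenoxy)-3-(tert-butyldimethylsilyloxy)-1-hydroxypropyl]-2,6-dimethoxyphenol | COc1cc([C@H](O)[C@H](CO[Si](C)(C)C(C)(C)C)Oc2c(OC)cc([C@@H]3Oc4c(OC)cc(Br)cc4[C@H]3CO[Si](C)(C)C(C)(C)C)cc2OC)cc(OC)c1O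
F6 | step 18 | (R)-4-benzyl-3-[(aryloxy)acetyl]-1,3-oxazolidin-2-one, aryl = ring B of F5 | O=C1OC[C@@H](Cc2ccccc2)N1C(=O)COc1c(OC)cc([C@H](O)[C@H](CO[Si](C)(C)C(C)(C)C)Oc2c(OC)cc([C@@H]3Oc4c(OC)cc(Br)cc4[C@H]3CO[Si](C)(C)C(C)(C)C)cc2OC)cc1OC
F7 | step 18 | syn aldol adduct of F6 with 26, (2R,3S) in the new propanoyl unit | O=C1OC[C@@H](Cc2ccccc2)N1C(=O)[C@H](Oc1c(OC)cc([C@H](O)[C@H](CO[Si](C)(C)C(C)(C)C)Oc2c(OC)cc([C@@H]3Oc4c(OC)cc(Br)cc4[C@H]3CO[Si](C)(C)C(C)(C)C)cc2OC)cc1OC)[C@@H](O)c1ccc(O[Si](C(C)C)(C(C)C)C(C)C)c(OC)c1
F8 | step 18 | bis-threo triol, (1S,2S) in both units, upper primary hydroxyl free | COc1cc([C@H](O)[C@H](CO)Oc2c(OC)cc([C@H](O)[C@H](CO[Si](C)(C)C(C)(C)C)Oc3c(OC)cc([C@@H]4Oc5c(OC)cc(Br)cc5[C@H]4CO[Si](C)(C)C(C)(C)C)cc3OC)cc2OC)ccc1O[Si](C(C)C)(C(C)C)C(C)C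
F9 | step 18 | bis-threo diol, the (1S,2S)/(1S,2S) diastereomer of 31 | COc1cc([C@H](O)[C@H](CO[Si](C)(C)C(C)(C)C)Oc2c(OC)cc([C@H](O)[C@H](CO[Si](C)(C)C(C)(C)C)Oc3c(OC)cc([C@@H]4Oc5c(OC)cc(Br)cc5[C@H]4CO[Si](C)(C)C(C)(C)C)cc3OC)cc2OC)ccc1O[Si](C(C)C)(C(C)C)C(C)C
F10 | step 18 | bis(4-nitrobenzoate) of 31 | COc1cc([C@@H](OC(=O)c2ccc(cc2)[N+](=O)[O-])[C@H](CO[Si](C)(C)C(C)(C)C)Oc2c(OC)cc([C@@H](OC(=O)c3ccc(cc3)[N+](=O)[O-])[C@H](CO[Si](C)(C)C(C)(C)C)Oc3c(OC)cc([C@@H]4Oc5c(OC)cc(Br)cc5[C@H]4CO[Si](C)(C)C(C)(C)C)cc3OC)cc2OC)ccc1O[Si](C(C)C)(C(C)C)C(C)C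
F11 | step 10 | ethyl (4-DBF-2,6-dimethoxyphenoxy)acetate | CCOC(=O)COc1c(OC)cc([C@@H]2Oc3c(OC)cc(Br)cc3[C@H]2CO[Si](C)(C)C(C)(C)C)cc1OC
F12 | step 10 | ethyl (diethoxyphosphanyl)(4-DBF-2,6-dimethoxyphenoxy)acetate | CCOC(=O)C(Oc1c(OC)cc([C@@H]2Oc3c(OC)cc(Br)cc3[C@H]2CO[Si](C)(C)C(C)(C)C)cc1OC)P(OCC)OCC
F13 | step 11 | ethyl 2-(4-DBF-2,6-dimethoxyphenoxy)-3-[4-(tert-butyldimethylsilyloxy)-3,5-dimethoxyphenyl]-3-hydroxypropanoate (mixture of diastereomers) | CCOC(=O)C(Oc1c(OC)cc([C@@H]2Oc3c(OC)cc(Br)cc3[C@H]2CO[Si](C)(C)C(C)(C)C)cc1OC)C(O)c1cc(OC)c(O[Si](C)(C)C(C)(C)C)c(OC)c1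
F14 | step 11 | methanesulfonate of F13 | CCOC(=O)C(Oc1c(OC)cc([C@@H]2Oc3c(OC)cc(Br)cc3[C@H]2CO[Si](C)(C)C(C)(C)C)cc1OC)C(OS(C)(=O)=O)c1cc(OC)c(O[Si](C)(C)C(C)(C)C)c(OC)c1
F0 | step 19 | none | none
A1 | alternative 1 | methyl 2-diazo-2-{5-bromo-3-methoxy-2-[3,5-dimethoxy-4-(methoxymethoxy)benzyloxy]phenyl}acetate | COCOc1c(OC)cc(COc2c(OC)cc(Br)cc2C(=[N+]=[N-])C(=O)OC)cc1OC
A2 | alternative 1 | methyl (2R,3R)-5-bromo-7-methoxy-2-[3,5-dimethoxy-4-(methoxymethoxy)phenyl]-2,3-dihydrobenzofuran-3-carboxylate | COCOc1c(OC)cc([C@@H]2Oc3c(OC)cc(Br)cc3[C@H]2C(=O)OC)cc1OC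
A3 | alternative 2 | (S)-2-(5-bromo-2-hydroxy-3-methoxyphenyl)-3-(4-hydroxy-3,5-dimethoxyphenyl)propan-1-ol | OC[C@@H](Cc1cc(OC)c(O)c(OC)c1)c1cc(Br)cc(OC)c1O
A4 | alternative 2 | (2R,3S)-5-bromo-3-(hydroxymethyl)-2-(4-hydroxy-3,5-dimethoxyphenyl)-7-methoxy-2,3-dihydrobenzofuran | Oc1c(OC)cc([C@@H]2Oc3c(OC)cc(Br)cc3[C@H]2CO)cc1OC
A5 | alternative 3 | 4-bromo-6-[2-(tert-butyldimethylsilyloxy)ethylidene]-2-methoxycyclohexa-2,4-dien-1-one (ortho-quinone methide) | O=C1C(OC)=CC(Br)=CC1=CCO[Si](C)(C)C(C)(C)C
A6 | alternative 3 | (2R,5R)-1-[3,5-dimethoxy-4-(methoxymethoxy)benzyl]-2,5-dimethylthiolan-1-ium triflate | COCOc1c(OC)cc(C[S+]2[C@H](C)CC[C@H]2C)cc1OC.[O-]S(=O)(=O)C(F)(F)F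
A7 | alternative 3 | (2R,3S)-5-bromo-3-[(tert-butyldimethylsilyloxy)methyl]-7-methoxy-2-[3,5-dimethoxy-4-(methoxymethoxy)phenyl]-2,3-dihydrobenzofuran | COCOc1c(OC)cc([C@@H]2Oc3c(OC)cc(Br)cc3[C@H]2CO[Si](C)(C)C(C)(C)C)cc1OC
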